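The amounts in these flasks are lopsided: 0.10 M of L goes in as 2 portions, against G between 0.400 mM and 2.00 mM, and the question is how much free J stands at the end.

| flask | L | G | remark | time |
|---|---|---|---|---|
| Tuesday's | 0.067 M (in portions, 2) | 0.40 mM | run made earlier; portions every 8.0 h |  |
| Monday's | 0.20 M (in portions, 2) | 0.40 mM | run made earlier; portions every 8.0 h |  |
| alder | 0.10 M (in portions, 2) | 0.400 mM | the portions of L follow each other after 8.0 h, the first at the start | 15 d |
| ash | 0.10 M (in portions, 2) | 0.600 mM | the portions of L follow each other after 8.0 h, the first at the start | 15 d |
| elm | 0.10 M (in portions, 2) | 0.800 mM | the portions of L follow each other after 8.0 h, the first at the start | 15 d |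
| birch | 0.10 M (in portions, 2) | 1.20 mM | the portions of L follow each other after 8.0 h, the first at the start | 15 d |
| maple | 0.10 M (in portions, 2) | 2.00 mM | the portions of L follow each other after 8.0 h, the first at the start | 15 d |

| run | time / d | J / % | L / % |
|---|---|---|---|
| Tuesday's | 0.208 | 35.1 | 1.7 |
| Tuesday's | 0.625 | 73.6 | 0.9 |
| Tuesday's | 1.04 | 74.4 | 1.2 |
| Tuesday's | 1.67 | 73.7 | 0.2 |
| Tuesday's | 2.50 | 74.0 | 0.2 |
| Tuesday's | 3.00 | 75.7 | 0 |
| Monday's | 0.208 | 25.3 | 1.0 |
| Monday's | 0.625 | 51.8 | 0 |
| Monday's | 1.04 | 52.3 | 0 |
| Monday's | 1.67 | 52.2 | 0 |
| Monday's | 2.50 | 50.9 | 0 |
| Monday's | 3.00 | 51.2 | 2.1 |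

(each reading ± 1 percentage point)

- the numbers in the tables scatter with a standard deviation of 1 percentage point
- a reading or a percentage of J counts all its forms, free or not
- the concentration of J that is asked is that of its free form alone
- "hardly changes" means that all values lie within two and a half points (for a concentration: within two and a half percent of the largest)
- no earlier run changes the charge of G; that part of a forecast is a guess

* [J] (only what is free in solution) at the end for alder, ash, elm, birch, maple, in this order
* how the row runs (falls, then rises / hardly changes / rises, then falls / falls all the way / rises all the way)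

I began with the two runs. After the last portion had reacted, J stayed level, at 74.3% of the L charged on Tuesday and 51.7% on Monday. So the bigger portions gave the lower share. I read this as a first-order step to J competing with a loss of second order in L. A portion of concentration p then gives J = a·ln(1 + p/a). Solving this for a gave 0.0438 M from Tuesday and 0.0430 M from Monday, two different portions. I carried their mean, 0.0434 M, as the crossover concentration a: the concentration of L at which the step to J and the loss go equally fast.

Then I ran alder slowly in my head. The first portion brings L to 0.0500 M, close to a, so at that instant about half of the L reacting becomes J. As L falls below a, the step to J takes over. Tuesday's reading at 0.208 d showed 1.7% of L and about half of the final J, well before the next portion at 8.0 h. So I treated the second portion as a fresh start, which makes 0.0665 M of J in all. No run varied G, so here I could only guess. I took it as a reagent used one for one, which would make its largest charge 2.00% of the L. I therefore expected a flat row near that J, with the free part unread, because the readings count every form of J.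

The forecast differed from me: it gave 0.067 M, 0.0745 M, 0.079 M, 0.084 M and 0.089 M, so that the row rises all the way, on the grounds that “G is far below J, so I guess it is a catalyst with a ∝ G”.

The flasks gave 0.0480 M, 0.0480 M, 0.0480 M, 0.0480 M and 0.0480 M: the row hardly changes.

    L → J (k = 0.00980 min⁻¹)
    E ⇌ J, rate k2*(cs2 - [J]) while solid is left; crystals form when [J] > cs2 (solubility = 48.0 mM, k = 0.00360 min⁻¹)
    2 L → Z (k = 0.110 M⁻¹ min⁻¹)
    L + G → X (k = 0.420 M⁻¹ min⁻¹)

In alder, L had a half-life of 1.2 h by the step to J and 2.9 d by the step with G, with concentrations held at their charge. At the end alder held 66.7% of J against my 66.5%, but 18.7% of that was the crystals E, and free J stood at 0.0480 M, the solubility 48 mM. For maple the same a reckons 66.5% again; that flask held 65.7%, with 17.7% as E and 0.0480 M free.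

The data stem from a simulated flask for an exercise; scatter was added.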